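## Retrosynthetic overview

1. Last ring closure: the C2=C3 bond, by intramolecular Knoevenagel condensation of a C2 aldehyde with the C3 β-keto ester (held as its C4 hemiketal). This closes the 10-membered carbocycle.
2. The C8 ester comes from N-methylurocanic acid (fragment C, C7N2) by Yamaguchi esterification; the C8 stereocentre comes from CBS reduction of a C8 ketone.
3. Key fragment union: the C8–C9 bond, by Fukuyama coupling of alkylzinc A (C1, C2, C9–C14; 12 C) with thioester B (C3–C8, C15; 9 C).
4. A comes from an Evans Diels–Alder reaction (sets C1, C10, C14). B comes from (S)-2-methylglycidol (C7) by alkyne homologation, formylation and an acetate aldol.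
5. Ring order: cyclohexene (Diels–Alder) → dihydrofuran hemiketal → 10-membered carbocycle.

Assumptions: sarcodictyin numbering is used (C15 = ester carbon); the recoverable Evans oxazolidinone is treated as an auxiliary reagent, not a starting material.

This route is a proposal designed from known reaction classes; it has not been run, and the final ring closure has no direct precedent.

## Fragment A (C1, C2, C9–C14)

**Step 1**
Reactants: 1, (2E)-3-methylpent-2-en-4-yn-1-ol
Product: 2, tert-butyl(dimethyl){[(2E)-3-methylpent-2-en-4-yn-1-yl]oxy}silane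
Conditions: TBSCl, imidazole, DMF, 0 °C → rt
Reagents that add atoms: TBSCl, CC(C)(C)[Si](C)(C)Cl
Why: Routine silylation; a weakly Lewis-basic silyl ether is chosen so the allylic oxygen survives the later Et2AlCl Diels–Alder.

**Step 2**
Reactants: 2
Product: 3, tert-butyl(dimethyl){[(2E)-3-methylpenta-2,4-dien-1-yl]oxy}silane
Conditions: H2 (1 atm), Lindlar catalyst, quinoline, hexane, rt, stopped at 1 equiv H2
Reagents that add atoms: none
Why: Lindlar semi-hydrogenation of the terminal alkyne gives the vinyl group and leaves the E-trisubstituted olefin untouched.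

**Step 3**
Reactants: 4, (2E)-4-methylpent-2-enoic acid
Product: 5, (4S)-4-benzyl-3-[(2E)-4-methylpent-2-enoyl]-1,3-oxazolidin-2-one
Conditions: PivCl, Et3N, THF, −20 °C; then (S)-4-benzyl-2-oxazolidinone, LiCl, rt
Reagents that add atoms: (S)-4-benzyl-2-oxazolidinone (auxiliary), O=C1N[C@@H](Cc2ccccc2)CO1
Why: Mixed-anhydride N-acylation of the Evans auxiliary.

**Step 4**
Reactants: 5 and 3 (2 equiv)
Product: 6, (4S)-4-benzyl-3-{[(1R,2R,6R)-2-({[tert-butyl(dimethyl)silyl]oxy}methyl)-3-methyl-6-(propan-2-yl)cyclohex-3-en-1-yl]carbonyl}-1,3-oxazolidin-2-one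
Conditions: Et2AlCl (1.5 equiv), CH2Cl2, −78 → −20 °C
Reagents that add atoms: none
Why: Evans asymmetric Diels–Alder. The diene adds endo to the face of the Al-chelated s-cis imide opposite the benzyl group, which sets C1. The E-dienophile puts the isopropyl group trans to the acyl group (C14). The E-diene in the endo mode puts the CH2OTBS arm cis to the acyl group (C10). The "ortho" regiochemistry follows from the 1-substituent of the diene and from the β-isopropyl carbon bonding to the unsubstituted diene terminus.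

**Step 5**
Reactants: 6
Product: 7, [(1R,2R,6R)-2-({[tert-butyl(dimethyl)silyl]oxy}methyl)-3-methyl-6-(propan-2-yl)cyclohex-3-en-1-yl]methanol
Conditions: LiBH4, MeOH (1.1 equiv), Et2O, 0 °C
Reagents that add atoms: none
Why: Reductive cleavage of the imide gives the C2 alcohol and returns the auxiliary; no stereocentre is touched.

**Step 6**
Reactants: 7
Product: 8, the C2-O-TBDPS, C9-O-TBS bis-silyl ether of the (1R,2R,6R)-diol
Conditions: TBDPSCl, imidazole, DMF, rt
Reagents that add atoms: TBDPSCl, CC(C)(C)[Si](Cl)(c1ccccc1)c1ccccc1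
Why: Silylation with a group that is more acid-stable than TBS, which allows the next differentiation.

**Step 7**
Reactants: 8
Product: 9, [(1R,2R,6R)-1-({[tert-butyl(diphenyl)silyl]oxy}methyl)-3-methyl-6-(propan-2-yl)cyclohex-3-en-2-yl]methanol (free C9-OH)
Conditions: CSA (0.1 equiv), MeOH/CH2Cl2, 0 °C
Reagents that add atoms: none
Why: Acidic methanolysis removes a primary TBS ether about 100 times faster than a primary TBDPS ether.

**Step 8**
Reactants: 9
Product: 10, tert-butyl{[(1R,2R,6R)-2-(iodomethyl)-3-methyl-6-(propan-2-yl)cyclohex-3-en-1-yl]methoxy}diphenylsilane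
Conditions: I2, PPh3, imidazole, CH2Cl2, 0 °C → rt
Reagents that add atoms: I2, II
Why: Appel-type (Garegg–Samuelsson) iodination of the primary alcohol.

## Fragment B (C3–C8, C15)

**Step 9**
Reactants: 11, (S)-2-methylglycidol
Product: 12, (2S)-3-[(4-methoxyphenyl)methoxy]-2-methylpropane-1,2-diol
Conditions: 4-MeOC6H4CH2OH (3 equiv), NaH, DMF, 0 → 60 °C
Reagents that add atoms: 4-methoxybenzyl alcohol, COc1ccc(CO)cc1
Why: Alkoxide opening of the epoxide at CH2. No bond to the quaternary carbon (future C7) is broken, and the competing Payne rearrangement of 2-methylglycidol is degenerate, so the configuration is kept.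

**Step 10**
Reactants: 12
Product: 13, (2R)-2-hydroxy-3-[(4-methoxyphenyl)methoxy]-2-methylpropanal
Conditions: SO3·pyridine, DMSO, i-Pr2NEt, CH2Cl2, 0 °C (used crude)
Reagents that add atoms: none
Why: Parikh–Doering oxidation of the primary alcohol; the tertiary alcohol cannot be oxidised and the aldehyde has no α-hydrogen.

**Step 11**
Reactants: 13
Product: 14, (2S)-1-[(4-methoxyphenyl)methoxy]-2-methylbut-3-yn-2-ol
Conditions: dimethyl (1-diazo-2-oxopropyl)phosphonate, K2CO3, MeOH, 0 °C → rt
Reagents that add atoms: Ohira–Bestmann reagent (adds C5), COP(=O)(OC)C(=[N+]=[N-])C(C)=O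
Why: Seyferth–Gilbert/Ohira–Bestmann homologation of the aldehyde to the terminal alkyne (C6≡C5).

**Step 12**
Reactants: 14
Product: 15, (4S)-4-hydroxy-5-[(4-methoxyphenyl)methoxy]-4-methylpent-2-ynal
Conditions: n-BuLi (2.1 equiv), THF, −78 °C; DMF; inverse quench into aq KH2PO4
Reagents that add atoms: DMF (adds C4 as CHO), CN(C)C=O
Why: Formylation of the alkoxide/acetylide dianion.

**Step 13**
Reactants: 15
Product: 16, methyl (3RS,6S)-3,6-dihydroxy-7-[(4-methoxyphenyl)methoxy]-6-methylhept-4-ynoate
Conditions: MeOAc, LDA (2.5 equiv), THF, −78 °C; then 15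
Reagents that add atoms: methyl acetate, COC(C)=O
Why: Acetate aldol 1,2-addition to the ynal installs C3 and C15. The new C4 carbinol is an inconsequential epimer mixture because it is oxidised later.

**Step 14**
Reactants: 16
Product: 17, methyl (3RS,6S)-7-[(4-methoxyphenyl)methoxy]-6-methyl-3,6-bis[(triethylsilyl)oxy]hept-4-ynoate
Conditions: TESOTf (2.5 equiv), 2,6-lutidine, CH2Cl2, −78 → 0 °C
Reagents that add atoms: TESOTf, CC[Si](CC)(CC)OS(=O)(=O)C(F)(F)F
Why: The silyl triflate protects both the secondary and the hindered tertiary propargylic alcohol.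

**Step 15**
Reactants: 17
Product: 18, methyl (3RS,6S)-7-hydroxy-6-methyl-3,6-bis[(triethylsilyl)oxy]hept-4-ynoate
Conditions: DDQ, CH2Cl2/pH 7 buffer, 0 °C
Reagents that add atoms: none
Why: Oxidative PMB cleavage under buffered conditions that TES ethers tolerate.

**Step 16**
Reactants: 18
Product: 19, (2S,5RS)-7-methoxy-2-methyl-7-oxo-2,5-bis[(triethylsilyl)oxy]hept-3-ynoic acid
Conditions: TEMPO (cat.), NaOCl (cat.), NaClO2, MeCN/pH 6.7 phosphate buffer, 35 °C
Reagents that add atoms: NaClO2/H2O (one O), [O-]Cl=O.[Na+] and O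
Why: TEMPO/chlorite oxidation takes the primary alcohol to the acid (C8) near neutral pH; the α-carbon is quaternary, so it cannot epimerise.

**Step 17**
Reactants: 19
Product: 20, S-ethyl (2S,5RS)-7-methoxy-2-methyl-7-oxo-2,5-bis[(triethylsilyl)oxy]hept-3-ynethioate
Conditions: EtSH, EDC·HCl, DMAP, CH2Cl2, 0 °C → rt
Reagents that add atoms: ethanethiol, CCS
Why: Steglich thioesterification gives the acyl partner for a ketone synthesis that tolerates the methyl ester.

## Fragment C

**Step 18**
Reactants: 21, 1-methyl-1H-imidazole-4-carbaldehyde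
Product: 22, (2E)-3-(1-methyl-1H-imidazol-4-yl)prop-2-enoic acid
Conditions: CH2(CO2H)2, pyridine, piperidine (cat.), 100 °C
Reagents that add atoms: malonic acid, OC(=O)CC(=O)O
Why: Knoevenagel–Doebner condensation with decarboxylation gives the E-acrylic acid.

## Assembly

**Step 19**
Reactants: 10 and 20
Product: 23, the C8 ketone (ring as in 10; C9H2–C8(=O)–C7(S)(CH3)(OTES)–C6≡C5–C4H(OTES)–C3H2–C15O2Me; C2 = CH2OTBDPS)
Conditions: 10, activated Zn dust, DMA, 45 °C; then 20, PdCl2(PPh3)2 (10 mol %), toluene, rt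
Reagents that add atoms: none
Why: Fukuyama coupling. The primary alkylzinc iodide acylates the Pd-activated thioester only, so the methyl ester, alkyne and silyl ethers survive and no stereocentre is touched.

**Step 20**
Reactants: 23
Product: 24, the (7S,8S)-C8 alcohol
Conditions: (R)-Me-CBS (1 equiv), BH3·SMe2, CH2Cl2, −30 °C
Reagents that add atoms: none
Why: Corey–Bakshi–Shibata reduction. The ketone lies between a quaternary carbon (large) and a CH2 (small), so (R)-CBS delivers hydride under reagent control to give the 8S carbinol.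

**Step 21**
Reactants: 24
Product: 25, the (5Z)-alkene (C5=C6 cis)
Conditions: H2 (1 atm), Lindlar catalyst, quinoline, EtOAc, rt
Reagents that add atoms: none
Why: syn semi-hydrogenation of the internal alkyne gives the Z-olefin needed for later hemiketal formation; the ring olefin is inert.

**Step 22**
Reactants: 25 and 22
Product: 26, the C8 (E)-N-methylurocanate ester
Conditions: 22, 2,4,6-trichlorobenzoyl chloride, Et3N, THF; then 25, DMAP, toluene, 40 °C
Reagents that add atoms: none (22 is the reactant)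
Why: Yamaguchi esterification of the hindered secondary alcohol, with retention at C8. Acylating C8 now also prevents it from competing with C7-OH in the later hemiketal formation.

**Step 23**
Reactants: 26
Product: 27, the triol (C2-OH, C4-OH, C7-OH free)
Conditions: HF·pyridine, excess pyridine, THF, 0 °C → rt
Reagents that add atoms: none
Why: Buffered fluoride removes the TBDPS group and both TES groups without touching the esters or ionising the tertiary allylic alcohol.

**Step 24**
Reactants: 27
Product: 28, the C2 aldehyde bearing the 2,5-dihydrofuran hemiketal (C4(OH)(CH2CO2Me)–O–C7)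
Conditions: Dess–Martin periodinane (2.5 equiv), NaHCO3, CH2Cl2, 0 °C → rt
Reagents that add atoms: none
Why: DMP oxidises the primary alcohol to the aldehyde and the allylic alcohol to the (Z)-enone, which the C7 hydroxyl traps at once as the five-membered hemiketal. C4 is freely epimerisable by ring–chain tautomerism.

**Step 25**
Reactants: 28
Product: 29, sarcodictyin A
Conditions: piperidine (0.3 equiv), AcOH (0.3 equiv), 4 Å MS, CH2Cl2 (1 mM), rt → 40 °C
Reagents that add atoms: none
Why: Intramolecular Knoevenagel condensation of the C2 aldehyde (as its iminium) with the ring–chain tautomeric β-keto ester forms C2=C3 and the 10-membered ring. The ring fixes the olefin geometry (C1 and C4 cis, ester exocyclic), and only the C4 epimer with C3 cis to C8 can bridge, so C4 settles in the natural configuration.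

## Compound list

1 | (2E)-3-methylpent-2-en-4-yn-1-ol | C#C/C(C)=C/CO | starting material
2 | TBS ether of 1 | C#C/C(C)=C/CO[Si](C)(C)C(C)(C)C | intermediate
3 | (2E)-3-methylpenta-2,4-dienyl TBS ether | C=C/C(C)=C/CO[Si](C)(C)C(C)(C)C | intermediate
4 | (2E)-4-methylpent-2-enoic acid | CC(C)/C=C/C(=O)O | starting material
5 | (4S)-4-benzyl-3-[(2E)-4-methylpent-2-enoyl]oxazolidin-2-one | CC(C)/C=C/C(=O)N1C(=O)OC[C@@H]1Cc1ccccc1 | intermediate
6 | Diels–Alder adduct, (1R,2R,6R) | O=C1OC[C@H](Cc2ccccc2)N1C(=O)[C@@H]1[C@@H](C(C)C)CC=C(C)[C@@H]1CO[Si](C)(C)C(C)(C)C | intermediate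
7 | (1R,2R,6R)-C2 alcohol, C9-OTBS | OC[C@@H]1[C@@H](C(C)C)CC=C(C)[C@@H]1CO[Si](C)(C)C(C)(C)C | intermediate
8 | C2-OTBDPS, C9-OTBS bis-silyl ether | CC(C)(C)[Si](c1ccccc1)(c1ccccc1)OC[C@@H]1[C@@H](C(C)C)CC=C(C)[C@@H]1CO[Si](C)(C)C(C)(C)C | intermediate
9 | C2-OTBDPS, C9-OH | CC(C)(C)[Si](c1ccccc1)(c1ccccc1)OC[C@@H]1[C@@H](C(C)C)CC=C(C)[C@@H]1CO | intermediate
10 | fragment A iodide | CC(C)(C)[Si](c1ccccc1)(c1ccccc1)OC[C@@H]1[C@@H](C(C)C)CC=C(C)[C@@H]1CI | intermediate
11 | (S)-2-methylglycidol | C[C@]1(CO)CO1 | starting material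
12 | (2S)-3-(PMB-oxy)-2-methylpropane-1,2-diol | COc1ccc(COC[C@@](C)(O)CO)cc1 | intermediate
13 | (2R)-2-hydroxy-3-(PMB-oxy)-2-methylpropanal | COc1ccc(COC[C@@](C)(O)C=O)cc1 | intermediate
14 | (2S)-1-(PMB-oxy)-2-methylbut-3-yn-2-ol | COc1ccc(COC[C@@](C)(O)C#C)cc1 | intermediate
15 | (4S)-4-hydroxy-5-(PMB-oxy)-4-methylpent-2-ynal | COc1ccc(COC[C@@](C)(O)C#CC=O)cc1 | intermediate
16 | methyl (3RS,6S)-3,6-dihydroxy-7-(PMB-oxy)-6-methylhept-4-ynoate | COc1ccc(COC[C@@](C)(O)C#CC(O)CC(=O)OC)cc1 | intermediate
17 | bis-TES ether of 16 | COc1ccc(COC[C@@](C)(O[Si](CC)(CC)CC)C#CC(O[Si](CC)(CC)CC)CC(=O)OC)cc1 | intermediate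
18 | methyl (3RS,6S)-7-hydroxy-6-methyl-3,6-bis(TES-oxy)hept-4-ynoate | OC[C@@](C)(O[Si](CC)(CC)CC)C#CC(O[Si](CC)(CC)CC)CC(=O)OC | intermediate
19 | (2S,5RS)-acid | OC(=O)[C@@](C)(O[Si](CC)(CC)CC)C#CC(O[Si](CC)(CC)CC)CC(=O)OC | intermediate
20 | fragment B S-ethyl thioester | CCSC(=O)[C@@](C)(O[Si](CC)(CC)CC)C#CC(O[Si](CC)(CC)CC)CC(=O)OC | intermediate
21 | 1-methyl-1H-imidazole-4-carbaldehyde | Cn1cnc(C=O)c1 | starting material
22 | (E)-N-methylurocanic acid (fragment C) | Cn1cnc(/C=C/C(=O)O)c1 | intermediate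
23 | C8 ketone | CC(C)(C)[Si](c1ccccc1)(c1ccccc1)OC[C@@H]1[C@@H](C(C)C)CC=C(C)[C@@H]1CC(=O)[C@@](C)(O[Si](CC)(CC)CC)C#CC(O[Si](CC)(CC)CC)CC(=O)OC | intermediate
24 | (7S,8S)-alcohol | CC(C)(C)[Si](c1ccccc1)(c1ccccc1)OC[C@@H]1[C@@H](C(C)C)CC=C(C)[C@@H]1C[C@H](O)[C@@](C)(O[Si](CC)(CC)CC)C#CC(O[Si](CC)(CC)CC)CC(=O)OC | intermediate
25 | (5Z)-alkene | CC(C)(C)[Si](c1ccccc1)(c1ccccc1)OC[C@@H]1[C@@H](C(C)C)CC=C(C)[C@@H]1C[C@H](O)[C@@](C)(O[Si](CC)(CC)CC)/C=C\C(O[Si](CC)(CC)CC)CC(=O)OC | intermediate
26 | C8 urocanate | CC(C)(C)[Si](c1ccccc1)(c1ccccc1)OC[C@@H]1[C@@H](C(C)C)CC=C(C)[C@@H]1C[C@H](OC(=O)/C=C/c1cn(C)cn1)[C@@](C)(O[Si](CC)(CC)CC)/C=C\C(O[Si](CC)(CC)CC)CC(=O)OC | intermediate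
27 | triol | OC[C@@H]1[C@@H](C(C)C)CC=C(C)[C@@H]1C[C@H](OC(=O)/C=C/c1cn(C)cn1)[C@@](C)(O)/C=C\C(O)CC(=O)OC | intermediate
28 | hemiketal aldehyde (seco-sarcodictyin) | O=C[C@@H]1[C@@H](C(C)C)CC=C(C)[C@@H]1C[C@H](OC(=O)/C=C/c1cn(C)cn1)[C@]1(C)C=CC(O)(CC(=O)OC)O1 | intermediate
29 | sarcodictyin A | COC(=O)/C1=C/[C@@H]2[C@@H](C(C)C)CC=C(C)[C@@H]2C[C@H](OC(=O)/C=C/c2cn(C)cn2)[C@]2(C)C=C[C@@]1(O)O2 | target

## Step count and risks

Total steps: 25.
Longest linear sequence: 16 steps (11 → 29: steps 9–17, then 19–25), which is 64% of the total.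

Steps most likely to fail:

1. **Step 25, Knoevenagel closure of the 10-membered ring.** The β-keto ester is masked as a hemiketal, the ring is medium-sized, and C1 could epimerise through the aldehyde enamine. Fallback: close the ring at C4–C5 instead. Fragment B is truncated at the terminal alkyne (C5–C8, from 14). The C2 aldehyde is extended with methyl cyanoacetate (then DIBAL-H, TIPSOTf, DIBAL-H) to the (Z)-enal. The ring is closed by intramolecular acetylide addition to that aldehyde (LiHMDS), followed by DMP, Lindlar reduction to the hemiketal, and late oxidation of C15 to the methyl ester; the urocanate is then attached after ring closure.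

2. **Step 4, Diels–Alder reaction.** The 1-CH2OR and 2-methyl groups of the diene direct in opposite senses, the dienophile is β-branched, and the diene may be acid-sensitive. Fallback: use the 2-silyloxy diene TBSOCH2–CH=C(Me)–C(OTES)=CH2, in which the oxygen and the 1-substituent direct the same bond. The resulting C12 silyl enol ether is converted to the enol triflate (MeLi; PhNTf2) and reduced (Pd(OAc)2/PPh3, HCO2H, Bu3N) to the C11=C12 olefin.

3. **Step 19, Fukuyama coupling.** The thioester is α-quaternary and may react slowly. Fallback: form C8–C9 by carbonyl addition instead of acyl cross-coupling. Alcohol 18 is oxidised to the aldehyde, and the Grignard reagent from 10 (t-BuLi, then MgBr2, −78 °C; aldehyde reacts far faster than the ester) is added to give the C8 carbinol directly. Any wrong C8 epimer is converged by DMP oxidation and CBS reduction.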